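**Retrosynthetic overview**

- The target is traced back through a lipase resolution (by way of its acetate) to the racemic cis 4-hydroxy enone, then to a 1-silyloxycyclohexene (Saegusa–Ito oxidation), then to a C4 boronate (C–B to C–OH with retention), then to a Diels–Alder adduct.
- Only one ring is formed, the six-membered carbocycle C1–C6 (C1 carbonyl, C3 methyl, C4 hydroxyl, C5 side chain). It is closed in a single intermolecular [4+2] that makes C3–C4 and C5–C6 between a C6=C1(OSi)–C2=C3 silyloxydiene and a C4=C5 (Z)-alkenylboronate.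
- Enabling feature: in the cyclohexenone ring the C1 carbonyl lies para to the C4 carbinol, and the C4–O and C5–C bonds are cis on neighbouring ring carbons. This is the retron of a 2-oxydiene plus a cis alkene; boron on C4 is a removable activating group that stands in for oxygen, and the C1=C2 silyl enol ether is the latent C2=C3 enone.
- The dienophile comes from geranylgeraniol (bromide, CuBr·SMe2-catalysed alkynylation to a 1,4-enyne, [Rh(cod)Cl]2/P(i-Pr)3-catalysed trans-hydroboration); the diene comes from pent-3-en-2-one.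

Key step: step 5

Remark: "geranylgeranyl" means the (2E,6E,10E)-3,7,11,15-tetramethylhexadeca-2,6,10,14-tetraen-1-yl group, taken intact from commercial all-E geranylgeraniol; steps 5 to 7 carry racemic cis material, and the (4S,5S) enantiomer is selected enzymatically in steps 8 and 9.

**Route**

Step 1
Reactants: 1 (2E,6E,10E)-geranylgeraniol
Product: 2 (2E,6E,10E)-1-bromo-3,7,11,15-tetramethylhexadeca-2,6,10,14-tetraene (geranylgeranyl bromide)
Conditions: PBr3 (0.4 equiv), Et2O, −10 °C
Reagents that add atoms: phosphorus tribromide, BrP(Br)Br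
Why: Allylic bromination with PBr3 at low temperature should proceed by SN2 displacement of the intermediate phosphite ester without allylic transposition, so the 2E geometry is kept.

Step 2
Reactants: 2 geranylgeranyl bromide; 3 ethynylmagnesium bromide
Product: 4 (4E,8E,12E)-5,9,13,17-tetramethyloctadeca-4,8,12,16-tetraen-1-yne
Conditions: CuBr·SMe2 (5 mol %), THF, 0 °C to rt
Reagents that add atoms: none
Why: CuBr·SMe2-catalysed cross-coupling of the alkynyl Grignard reagent with the primary allylic bromide should occur by SN2 attack at the unhindered terminus (SN2′ attack at the fully substituted carbon being disfavoured) and give the skipped 1,4-enyne with all E alkenes untouched.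

Step 3
Reactants: 4 (4E,8E,12E)-5,9,13,17-tetramethyloctadeca-4,8,12,16-tetraen-1-yne
Product: 5 4,4,5,5-tetramethyl-2-[(1Z,4E,8E,12E)-5,9,13,17-tetramethyloctadeca-1,4,8,12,16-pentaen-1-yl]-1,3,2-dioxaborolane
Conditions: HBpin, [Rh(cod)Cl]2 (1.5 mol %), P(i-Pr)3 (6 mol %), Et3N, cyclohexane, rt
Reagents that add atoms: pinacolborane, CC1(C)OBOC1(C)C
Why: [Rh(cod)Cl]2/P(i-Pr)3-catalysed anti-Markovnikov trans-hydroboration of the terminal alkyne (through a vinylidene complex) should place boron at the terminus cis to the chain and give the (Z)-alkenylboronate, while the trisubstituted alkenes are not hydroborated under these conditions.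

Step 4
Reactants: 6 (3E)-pent-3-en-2-one
Product: 7 tert-butyl(dimethyl)[(3E)-penta-1,3-dien-2-yloxy]silane
Conditions: TBSOTf, Et3N, Et2O, 0 °C
Reagents that add atoms: tert-butyldimethylsilyl trifluoromethanesulfonate, CC(C)(C)[Si](C)(C)OS(=O)(=O)C(F)(F)F
Why: Soft enolisation (O-silylation, then deprotonation of the methyl group next to the carbonyl by the amine) should give the cross-conjugated 2-silyloxydiene with the E alkene intact, which is a standard silyl enol ether formation.

Step 5
Reactants: 5 (Z)-alkenyl pinacol boronate; 7 tert-butyl(dimethyl)[(3E)-penta-1,3-dien-2-yloxy]silane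
Product: 8 rac-tert-butyl(dimethyl)({(4S,5S)-3-methyl-4-(4,4,5,5-tetramethyl-1,3,2-dioxaborolan-2-yl)-5-geranylgeranylcyclohex-1-en-1-yl}oxy)silane (boryl group and side chain cis; both C3 epimers)
Conditions: neat, 7 (3 equiv), BHT (2,6-di-tert-butyl-4-methylphenol, cat.), 150 °C, sealed tube
Reagents that add atoms: none
Why: This is a normal-demand, concerted but asynchronous Diels–Alder reaction in which the HOMO of the 2-silyloxydiene (largest coefficient at its CH2 terminus, the future C6) meets the LUMO of the alkenylboronate, lowered by the vacant boron p orbital and largest at the carbon β to boron (the future C5), so that C5–C6 and C3–C4 form in one transition state. The closest known reactions are the thermal Diels–Alder additions of alkenylboronic esters and of B-vinyl dialkylboranes to 1,3-dienes, which place boron para to a 2-donor substituent, and the cycloadditions of 2-silyloxydienes with activated alkenes. The only ring of the target, the six-membered carbocycle C1–C6, is closed in the intermolecular suprafacial [4+2] mode, with diene 7 supplying C6–C1–C2–C3 and the alkene of 5 supplying C4–C5. The two stereocentres that survive, C4 (boron) and C5 (side chain), should come out cis because the Z alkene adds suprafacially; no chiral element is present, so 8 forms as the racemate, and the third centre, C3, forms as an endo/exo mixture that step 7 erases. The step needs regioselectivity (boron next to the methyl-bearing carbon and para to the silyloxy group), secured by matched orbital coefficients that both donor substituents of the diene reinforce, and chemoselectivity, secured because the four isolated trisubstituted alkenes of the chain are inert as dienophiles; the price is the modest dienophilicity of a β-alkyl alkenylboronate, which is met with heat, excess diene and a radical inhibitor.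

Step 6
Reactants: 8 rac-cycloadduct boronate
Product: 10 rac-(1S,6S)-4-{[tert-butyl(dimethyl)silyl]oxy}-2-methyl-6-geranylgeranylcyclohex-3-en-1-ol (hydroxyl and side chain cis; both C2 epimers), via borate ester 9 (not isolated)
Conditions: NaBO3·4H2O, THF–H2O (1:1), 0 °C to rt
Reagents that add atoms: sodium perborate (NaBO3·4H2O), [Na+].[Na+].O[B-]1(O)OO[B-](O)(O)OO1
Why: Oxidation of the secondary alkylboronate (hydroperoxide adds to boron and the C4–B bond migrates to oxygen in a 1,2-shift with retention) should put the C4 oxygen cis to the side chain, and the mild, weakly basic medium should leave the silyl enol ether and the isolated alkenes alone.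

Step 7
Reactants: 10 rac-hydroxy silyl enol ether
Product: 11 rac-(4S,5S)-4-hydroxy-3-methyl-5-geranylgeranylcyclohex-2-en-1-one (cis racemate)
Conditions: Pd(OAc)2 (1.1 equiv), MeCN, rt
Reagents that add atoms: none
Why: In this Saegusa–Ito oxidation, Pd(OAc)2 should convert the silyl enol ether into the C2-palladated ketone (AcOPd–C2), and β-hydride elimination of the C3 hydrogen should give the C2=C3 enone regiospecifically, removing the C3 stereocentre and leaving C4 and C5 untouched.

Step 8
Reactants: 11 rac-cis hydroxy enone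
Product: 12 (1S,6S)-2-methyl-4-oxo-6-geranylgeranylcyclohex-2-en-1-yl acetate
Conditions: Candida antarctica lipase B (immobilised), vinyl acetate (3 equiv), MTBE, 30 °C, stopped near half conversion
Reagents that add atoms: vinyl acetate, C=COC(C)=O
Why: In this lipase-catalysed kinetic resolution by transesterification, the empirical size rule for lipases (the bulky C5 side acting as the large carbinol substituent) predicts acylation of the (4S) carbinol, so the (4S,5S) acetate should form while the (4R,5R) alcohol stays unreacted and is removed by chromatography.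

Step 9
Reactants: 12 (4S,5S) acetate
Product: 13 (4S,5S)-4-hydroxy-3-methyl-5-[(2E,6E,10E)-3,7,11,15-tetramethylhexadeca-2,6,10,14-tetraen-1-yl]cyclohex-2-en-1-one (CNP0277821.1)
Conditions: Candida antarctica lipase B (immobilised), n-BuOH, MTBE, 35 °C
Reagents that add atoms: none
Why: Enzymatic alcoholysis (transesterification to n-butanol) with the same lipase should cleave the acetate under neutral conditions that spare the γ-oxygenated enone, and its identical enantiopreference should raise the optical purity a second time.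

**Compound list**

1 | (2E,6E,10E)-3,7,11,15-tetramethylhexadeca-2,6,10,14-tetraen-1-ol (geranylgeraniol) | CC(C)=CCC/C(C)=C/CC/C(C)=C/CC/C(C)=C/CO | starting material
2 | (2E,6E,10E)-1-bromo-3,7,11,15-tetramethylhexadeca-2,6,10,14-tetraene (geranylgeranyl bromide) | CC(C)=CCC/C(C)=C/CC/C(C)=C/CC/C(C)=C/CBr | intermediate
3 | ethynylmagnesium bromide | C#C[Mg]Br | starting material
4 | (4E,8E,12E)-5,9,13,17-tetramethyloctadeca-4,8,12,16-tetraen-1-yne | CC(C)=CCC/C(C)=C/CC/C(C)=C/CC/C(C)=C/CC#C | intermediate
5 | 4,4,5,5-tetramethyl-2-[(1Z,4E,8E,12E)-5,9,13,17-tetramethyloctadeca-1,4,8,12,16-pentaen-1-yl]-1,3,2-dioxaborolane | CC(C)=CCC/C(C)=C/CC/C(C)=C/CC/C(C)=C/C/C=C\B1OC(C)(C)C(C)(C)O1 | intermediate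
6 | (3E)-pent-3-en-2-one | C/C=C/C(C)=O | starting material
7 | tert-butyl(dimethyl)[(3E)-penta-1,3-dien-2-yloxy]silane | C/C=C/C(=C)O[Si](C)(C)C(C)(C)C | intermediate
8 | rac-tert-butyl(dimethyl)({(4S,5S)-3-methyl-4-(4,4,5,5-tetramethyl-1,3,2-dioxaborolan-2-yl)-5-geranylgeranylcyclohex-1-en-1-yl}oxy)silane; boryl group and side chain cis, both C3 epimers, both enantiomers written | CC(C)=CCC/C(C)=C/CC/C(C)=C/CC/C(C)=C/C[C@H]1CC(O[Si](C)(C)C(C)(C)C)=CC(C)[C@H]1B2OC(C)(C)C(C)(C)O2.CC(C)=CCC/C(C)=C/CC/C(C)=C/CC/C(C)=C/C[C@@H]1CC(O[Si](C)(C)C(C)(C)C)=CC(C)[C@@H]1B2OC(C)(C)C(C)(C)O2 | intermediate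
9 | rac-2-({(1S,6S)-4-{[tert-butyl(dimethyl)silyl]oxy}-2-methyl-6-geranylgeranylcyclohex-3-en-1-yl}oxy)-4,4,5,5-tetramethyl-1,3,2-dioxaborolane; borate ester, both C2 epimers, both enantiomers written | CC(C)=CCC/C(C)=C/CC/C(C)=C/CC/C(C)=C/C[C@H]1CC(O[Si](C)(C)C(C)(C)C)=CC(C)[C@H]1OB2OC(C)(C)C(C)(C)O2.CC(C)=CCC/C(C)=C/CC/C(C)=C/CC/C(C)=C/C[C@@H]1CC(O[Si](C)(C)C(C)(C)C)=CC(C)[C@@H]1OB2OC(C)(C)C(C)(C)O2 | intermediate
10 | rac-(1S,6S)-4-{[tert-butyl(dimethyl)silyl]oxy}-2-methyl-6-geranylgeranylcyclohex-3-en-1-ol; hydroxyl and side chain cis, both C2 epimers, both enantiomers written | CC(C)=CCC/C(C)=C/CC/C(C)=C/CC/C(C)=C/C[C@H]1CC(O[Si](C)(C)C(C)(C)C)=CC(C)[C@H]1O.CC(C)=CCC/C(C)=C/CC/C(C)=C/CC/C(C)=C/C[C@@H]1CC(O[Si](C)(C)C(C)(C)C)=CC(C)[C@@H]1O | intermediate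
11 | rac-(4S,5S)-4-hydroxy-3-methyl-5-geranylgeranylcyclohex-2-en-1-one; cis racemate, both enantiomers written | CC(C)=CCC/C(C)=C/CC/C(C)=C/CC/C(C)=C/C[C@H]1CC(=O)C=C(C)[C@H]1O.CC(C)=CCC/C(C)=C/CC/C(C)=C/CC/C(C)=C/C[C@@H]1CC(=O)C=C(C)[C@@H]1O | intermediate
12 | (1S,6S)-2-methyl-4-oxo-6-geranylgeranylcyclohex-2-en-1-yl acetate | CC(C)=CCC/C(C)=C/CC/C(C)=C/CC/C(C)=C/C[C@H]1CC(=O)C=C(C)[C@H]1OC(C)=O | intermediate
13 | (4S,5S)-4-hydroxy-3-methyl-5-[(2E,6E,10E)-3,7,11,15-tetramethylhexadeca-2,6,10,14-tetraen-1-yl]cyclohex-2-en-1-one (CNP0277821.1) | CC(C)=CCC/C(C)=C/CC/C(C)=C/CC/C(C)=C/C[C@H]1CC(=O)C=C(C)[C@H]1O | target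

**Step count**

Total steps: 9. Longest linear sequence: 8 (steps 1, 2, 3, 5, 6, 7, 8, 9, from geranylgeraniol).

**Steps most likely to fail**

Step 5. What may go wrong: the cycloaddition of the weakly activated β-alkyl alkenylboronate may be too slow, so that dimerisation of the diene or erosion of regiocontrol takes over at the temperature needed. The fallback changes the dienophile class to a dialkyl(alkenyl)borane, which is a much stronger dienophile toward 2-silyloxydienes and has the same para orientation. It sets out from 4. Deprotonation and iodination (n-BuLi, then I2, THF, −78 °C) should give the iodoalkyne F1. Hydroboration with dicyclohexylborane followed by protonolysis with acetic acid should give the (1Z)-iodoalkene F2. Iodine–lithium exchange (t-BuLi, Et2O, −78 °C), capture with B-methoxy-9-BBN and removal of methoxide with BF3·OEt2 should give the B-[(1Z)-alkenyl]-9-borabicyclo[3.3.1]nonane F3. F3 and 7 should combine at 25–60 °C to the cycloadduct F4, which trimethylamine N-oxide would oxidise in the same flask (retention at C4) to 10, where the route is rejoined.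

Step 8. What may go wrong: the lipase may discriminate the two enantiomers poorly, or acylate the hindered cis carbinol too slowly. The fallback replaces the enzymatic resolution by separation of covalent diastereomers. It sets out from 11. Esterification with (S)-2-methoxy-2-phenylacetic acid (EDC, DMAP, CH2Cl2, 0 °C) should give the (4S,5S) ester F6 and the (4R,5R) ester F7, which are separated by chromatography. Methanolysis of F6 (K2CO3, MeOH, 0 °C) should release 13, where the route ends.

Step 7. What may go wrong: dehydrosilylation may be incomplete, with protodesilylation to the saturated ketone, or Pd(OAc)2 may oxidise the side-chain alkenes or the free carbinol. The fallback reaches the enone by selenoxide elimination. It sets out from 10. PhSeCl (CH2Cl2, −78 °C) should selenenylate the silyl enol ether regiospecifically at C2 to give the α-phenylselanyl ketone F5. Oxidation with NaIO4 (NaHCO3, MeOH–H2O, 0 °C to rt) and syn elimination of the selenoxide toward the C3 hydrogen should give 11, where the route is rejoined.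

Further compounds
F1 | step 5 | (4E,8E,12E)-1-iodo-5,9,13,17-tetramethyloctadeca-4,8,12,16-tetraen-1-yne | CC(C)=CCC/C(C)=C/CC/C(C)=C/CC/C(C)=C/CC#CI
F2 | step 5 | (1Z,4E,8E,12E)-1-iodo-5,9,13,17-tetramethyloctadeca-1,4,8,12,16-pentaene | CC(C)=CCC/C(C)=C/CC/C(C)=C/CC/C(C)=C/C/C=C\I
F3 | step 5 | 9-[(1Z,4E,8E,12E)-5,9,13,17-tetramethyloctadeca-1,4,8,12,16-pentaen-1-yl]-9-borabicyclo[3.3.1]nonane | CC(C)=CCC/C(C)=C/CC/C(C)=C/CC/C(C)=C/C/C=C\B1C2CCCC1CCC2
F4 | step 5 | rac-{[4-(9-borabicyclo[3.3.1]nonan-9-yl)-3-methyl-5-geranylgeranylcyclohex-1-en-1-yl]oxy}(tert-butyl)dimethylsilane; boryl group and side chain cis, both C3 epimers, both enantiomers written | CC(C)=CCC/C(C)=C/CC/C(C)=C/CC/C(C)=C/C[C@H]1CC(O[Si](C)(C)C(C)(C)C)=CC(C)[C@H]1B2C3CCCC2CCC3.CC(C)=CCC/C(C)=C/CC/C(C)=C/CC/C(C)=C/C[C@@H]1CC(O[Si](C)(C)C(C)(C)C)=CC(C)[C@@H]1B2C3CCCC2CCC3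
F5 | step 7 | rac-4-hydroxy-3-methyl-2-(phenylselanyl)-5-geranylgeranylcyclohexan-1-one; hydroxyl and side chain cis, C2 and C3 epimers, both enantiomers written | CC(C)=CCC/C(C)=C/CC/C(C)=C/CC/C(C)=C/C[C@H]1CC(=O)C([Se]c2ccccc2)C(C)[C@H]1O.CC(C)=CCC/C(C)=C/CC/C(C)=C/CC/C(C)=C/C[C@@H]1CC(=O)C([Se]c2ccccc2)C(C)[C@@H]1O
F6 | step 8 | (1S,6S)-2-methyl-4-oxo-6-geranylgeranylcyclohex-2-en-1-yl (2S)-methoxy(phenyl)acetate | CC(C)=CCC/C(C)=C/CC/C(C)=C/CC/C(C)=C/C[C@H]1CC(=O)C=C(C)[C@H]1OC(=O)[C@@H](OC)c2ccccc2
F7 | step 8 | (1R,6R)-2-methyl-4-oxo-6-geranylgeranylcyclohex-2-en-1-yl (2S)-methoxy(phenyl)acetate | CC(C)=CCC/C(C)=C/CC/C(C)=C/CC/C(C)=C/C[C@@H]1CC(=O)C=C(C)[C@@H]1OC(=O)[C@@H](OC)c2ccccc2
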